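**Retrosynthetic overview**

1. Bisoflavolin J comes from acid removal of three MOM ethers from the fully protected bis-isoflavone.
2. Key disconnection: the C2=C3 double bond in ring C of the 8-aryloxy-7-hydroxyisoflavone half, i.e. the O1–C2H=C3(aryl)–C4(=O) vinylogous ester. C2 goes back to an aryl vinyl ether on the ring A oxygen and C3 to the methylene-bearing carbon of a 1,2-diarylprop-2-en-1-one (ring-closing metathesis, ethene lost).
3. That diene comes from O-vinylation and α-methylenation of a 2-hydroxydeoxybenzoin, itself made by Friedel–Crafts acylation of a 2-aryloxyresorcinol ring with 4-hydroxyphenylacetic acid.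
4. The 8-chloro-7-hydroxyisoflavone half comes from one-pot acylation and formylative ring closure of 2-chlororesorcinol with an aryloxyphenylacetic acid; its diaryl ether C–O bond is made first by SNAr of 2,6-dimethoxyphenol on 4'-fluoroacetophenone.
5. Ring order: ring C of the chloro half (step 3), then ring C of the aryloxy half (step 9); all benzene rings are bought.

Key step: step 9

Remark on the chemistry: the target has no stereocentre and no stereogenic double bond, so no stereocontrol is needed; chromenone positions are numbered O1, C2, C3, C4, C4a, C5–C8, C8a.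

**Route**

Step 1
Reactants: 1 2,6-dimethoxyphenol; 2 4'-fluoroacetophenone
Product: 3 1-[4-(2,6-dimethoxyphenoxy)phenyl]ethan-1-one
Conditions: K2CO3, DMF, 140 °C
Reagents that add atoms: none
Why: Nucleophilic aromatic substitution (SNAr), in which the para-acetyl group activates the C–F bond enough for the hindered phenoxide to displace fluoride.

Step 2
Reactants: 3 1-[4-(2,6-dimethoxyphenoxy)phenyl]ethan-1-one
Product: 5 [4-(2,6-dimethoxyphenoxy)phenyl]acetic acid, via thiomorpholide 4 (not isolated)
Conditions: S8, morpholine, 130 °C; then NaOH, aq. EtOH, reflux; then aq. HCl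
Reagents that add atoms: water O (as hydroxide of aqueous NaOH, [Na+].[OH-]); sulfur S1SSSSSSS1 and morpholine C1COCCN1 add atoms to intermediate 4 only
Why: The Willgerodt–Kindler reaction moves the oxidised carbon to the chain end as a thioamide, and alkaline hydrolysis should then give the arylacetic acid while the methyl ethers and the diaryl ether stay intact.

Step 3
Reactants: 5 [4-(2,6-dimethoxyphenoxy)phenyl]acetic acid; 6 2-chlororesorcinol
Product: 8 8-chloro-3-[4-(2,6-dimethoxyphenoxy)phenyl]-7-hydroxy-4H-chromen-4-one, via deoxybenzoin 7 (not isolated)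
Conditions: BF3·OEt2, 85 °C; then DMF, MsCl, 70 °C; aq. work-up
Reagents that add atoms: N,N-dimethylformamide CN(C)C=O (supplies the C2–H carbon)
Why: BF3-mediated Friedel–Crafts acylation of the free resorcinol at C4 (ortho and para to the two hydroxyls) is followed in the same pot by Vilsmeier-type C-formylation of the activated methylene and ring closure of the ortho-hydroxyl onto the formyl carbon, the established one-pot isoflavone synthesis.

Step 4
Reactants: 8 8-chloro-3-[4-(2,6-dimethoxyphenoxy)phenyl]-7-hydroxy-4H-chromen-4-one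
Product: 9 8-chloro-3-[4-(2,6-dihydroxyphenoxy)phenyl]-7-hydroxy-4H-chromen-4-one
Conditions: BBr3, CH2Cl2, −78 °C to rt; H2O
Reagents that add atoms: none
Why: Lewis-acid cleavage of aryl methyl ethers by BBr3 should free both hydroxyls, and the diaryl ether, aryl chloride and chromenone are inert to it.

Step 5
Reactants: 9 8-chloro-3-[4-(2,6-dihydroxyphenoxy)phenyl]-7-hydroxy-4H-chromen-4-one; 10 4-hydroxyphenylacetic acid
Product: 11 8-chloro-3-[4-(2,6-dihydroxy-3-{[4-hydroxyphenyl]acetyl}phenoxy)phenyl]-7-hydroxy-4H-chromen-4-one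
Conditions: BF3·OEt2, 85 °C; aq. NaOAc work-up
Reagents that add atoms: none
Why: Friedel–Crafts acylation in BF3·OEt2 should go to the only doubly activated carbon (ortho to one hydroxyl and para to the other on the 2-aryloxyresorcinol ring), since the acyl-substituted chromenone ring and the diaryl ether ring are much poorer nucleophiles.

Step 6
Reactants: 11 8-chloro-3-[4-(2,6-dihydroxy-3-{[4-hydroxyphenyl]acetyl}phenoxy)phenyl]-7-hydroxy-4H-chromen-4-one
Product: 12 8-chloro-3-[4-(2-hydroxy-6-(methoxymethoxy)-3-{[4-(methoxymethoxy)phenyl]acetyl}phenoxy)phenyl]-7-(methoxymethoxy)-4H-chromen-4-one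
Conditions: MOMCl (3.3 equiv), K2CO3, acetone, 0 °C to rt
Reagents that add atoms: chloromethyl methyl ether COCCl
Why: Williamson-type O-alkylation should take the three free phenols and spare the hydroxyl hydrogen-bonded to the ketone, the usual selectivity for ortho-hydroxyaryl ketones.

Step 7
Reactants: 12 8-chloro-3-[4-(2-hydroxy-6-(methoxymethoxy)-3-{[4-(methoxymethoxy)phenyl]acetyl}phenoxy)phenyl]-7-(methoxymethoxy)-4H-chromen-4-one
Product: 13 8-chloro-3-[4-(2-(ethenyloxy)-6-(methoxymethoxy)-3-{[4-(methoxymethoxy)phenyl]acetyl}phenoxy)phenyl]-7-(methoxymethoxy)-4H-chromen-4-one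
Conditions: vinyl acetate (5 equiv), [Ir(cod)Cl]2 (2 mol%), Na2CO3 (0.6 equiv), PhMe, 100 °C
Reagents that add atoms: vinyl acetate C=COC(C)=O
Why: Iridium-catalysed transfer vinylation of a phenol (addition of the iridium aryloxide across vinyl acetate, then β-acetate elimination) runs under nearly neutral conditions that leave the MOM acetals, the enolisable ketone and the chromenone untouched.

Step 8
Reactants: 13 8-chloro-3-[4-(2-(ethenyloxy)-6-(methoxymethoxy)-3-{[4-(methoxymethoxy)phenyl]acetyl}phenoxy)phenyl]-7-(methoxymethoxy)-4H-chromen-4-one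
Product: 15 1-{3-[4-(8-chloro-7-(methoxymethoxy)-4-oxo-4H-chromen-3-yl)phenoxy]-2-(ethenyloxy)-4-(methoxymethoxy)phenyl}-2-[4-(methoxymethoxy)phenyl]prop-2-en-1-one, via Mannich base 14 (not isolated)
Conditions: (Me2N)2CH2 (3 equiv), Ac2O (4 equiv), DMF, rt to 60 °C
Reagents that add atoms: N,N,N',N'-tetramethylmethanediamine CN(C)CN(C)C (supplies the =CH2 carbon)
Why: Mannich α-methylenation, in which the iminium acetate formed from the aminal and Ac2O aminomethylates the only enolisable carbon and N-acetylation of the Mannich base triggers β-elimination; no acid is present, so the vinyl ether and MOM groups survive, and excess Ac2O traps dimethylamine before it can add to the enone or the chromenone.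

Step 9
Reactants: 15 1-{3-[4-(8-chloro-7-(methoxymethoxy)-4-oxo-4H-chromen-3-yl)phenoxy]-2-(ethenyloxy)-4-(methoxymethoxy)phenyl}-2-[4-(methoxymethoxy)phenyl]prop-2-en-1-one
Product: 16 8-chloro-7-(methoxymethoxy)-3-[4-({7-(methoxymethoxy)-3-[4-(methoxymethoxy)phenyl]-4-oxo-4H-chromen-8-yl}oxy)phenyl]-4H-chromen-4-one
Conditions: second-generation Grubbs catalyst (H2IMes)(PCy3)Cl2Ru=CHPh (10 mol%, two portions), PhMe (0.005 M), 90 °C, Ar sparge
Reagents that add atoms: none
Why: Proposed new method: the ruthenium benzylidene should first exchange with the unhindered terminal vinyl ether (the 1,1-disubstituted, acyl-conjugated alkene initiates far more slowly) to give an aryloxymethylidene Ru=CH–OAr, which adds in a [2+2] sense to the 2-arylpropenone alkene held ortho on ring A, and cycloreversion of the ruthenacyclobutane releases the chromen-4-one and Ru=CH2, which re-enters at the next vinyl ether with loss of ethene. The closest known reactions are ring-closing metatheses of aryl vinyl or propenyl ethers to benzofurans and chromenes and of acrylates to coumarins and butenolides; closure of an enol ether onto an α-aryl enone to give a chromen-4-one has not been shown. Ring C closes as a six-membered ring with the new C2=C3 bond endocyclic, the two alkenes being held 1,2 on an arene, and the gain of 4-pyranone (vinylogous ester) conjugation together with removal of ethene should make closure irreversible. No stereocentre is formed. The step needs ring closure to outrun arrest of the catalyst as a heteroatom-stabilised carbene and intermolecular cross-metathesis or hetero-Diels–Alder dimerisation of the enone; the vinyl ether oxygen is a weak donor because its ring carries the acyl group, so the carbene should stay reactive, and high dilution, heating and the argon sparge favour the intramolecular path.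

Step 10
Reactants: 16 8-chloro-7-(methoxymethoxy)-3-[4-({7-(methoxymethoxy)-3-[4-(methoxymethoxy)phenyl]-4-oxo-4H-chromen-8-yl}oxy)phenyl]-4H-chromen-4-one
Product: 17 bisoflavolin J, 8-chloro-7-hydroxy-3-(4-{[7-hydroxy-3-(4-hydroxyphenyl)-4-oxo-4H-chromen-8-yl]oxy}phenyl)-4H-chromen-4-one
Conditions: 3 M aq. HCl, MeOH–THF, 55 °C
Reagents that add atoms: none
Why: Acid-catalysed acetal hydrolysis should remove all three MOM ethers, and the chromenones, the diaryl ether and the aryl chloride are stable to dilute acid.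

**Compound list**

1 | 2,6-dimethoxyphenol | COc1cccc(OC)c1O | starting material
2 | 4'-fluoroacetophenone | CC(=O)c1ccc(F)cc1 | starting material
3 | 1-[4-(2,6-dimethoxyphenoxy)phenyl]ethan-1-one | CC(=O)c1ccc(Oc2c(OC)cccc2OC)cc1 | intermediate
4 | 2-[4-(2,6-dimethoxyphenoxy)phenyl]-1-(morpholin-4-yl)ethane-1-thione (thiomorpholide, not isolated) | S=C(Cc1ccc(Oc2c(OC)cccc2OC)cc1)N1CCOCC1 | intermediate
5 | [4-(2,6-dimethoxyphenoxy)phenyl]acetic acid | OC(=O)Cc1ccc(Oc2c(OC)cccc2OC)cc1 | intermediate
6 | 2-chlororesorcinol | Oc1cccc(O)c1Cl | starting material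
7 | 1-(3-chloro-2,4-dihydroxyphenyl)-2-[4-(2,6-dimethoxyphenoxy)phenyl]ethan-1-one (deoxybenzoin, not isolated) | O=C(Cc1ccc(Oc2c(OC)cccc2OC)cc1)c1ccc(O)c(Cl)c1O | intermediate
8 | 8-chloro-3-[4-(2,6-dimethoxyphenoxy)phenyl]-7-hydroxy-4H-chromen-4-one | O=c1c(-c2ccc(Oc3c(OC)cccc3OC)cc2)coc2c(Cl)c(O)ccc12 | intermediate
9 | 8-chloro-3-[4-(2,6-dihydroxyphenoxy)phenyl]-7-hydroxy-4H-chromen-4-one | O=c1c(-c2ccc(Oc3c(O)cccc3O)cc2)coc2c(Cl)c(O)ccc12 | intermediate
10 | 4-hydroxyphenylacetic acid | O=C(O)Cc1ccc(O)cc1 | starting material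
11 | 8-chloro-3-[4-(2,6-dihydroxy-3-{[4-hydroxyphenyl]acetyl}phenoxy)phenyl]-7-hydroxy-4H-chromen-4-one | O=c1c(-c2ccc(Oc3c(O)ccc(C(=O)Cc4ccc(O)cc4)c3O)cc2)coc2c(Cl)c(O)ccc12 | intermediate
12 | 8-chloro-3-[4-(2-hydroxy-6-(methoxymethoxy)-3-{[4-(methoxymethoxy)phenyl]acetyl}phenoxy)phenyl]-7-(methoxymethoxy)-4H-chromen-4-one | COCOc1ccc(CC(=O)c2ccc(OCOC)c(Oc3ccc(-c4coc5c(Cl)c(OCOC)ccc5c4=O)cc3)c2O)cc1 | intermediate
13 | 8-chloro-3-[4-(2-(ethenyloxy)-6-(methoxymethoxy)-3-{[4-(methoxymethoxy)phenyl]acetyl}phenoxy)phenyl]-7-(methoxymethoxy)-4H-chromen-4-one | COCOc1ccc(CC(=O)c2ccc(OCOC)c(Oc3ccc(-c4coc5c(Cl)c(OCOC)ccc5c4=O)cc3)c2OC=C)cc1 | intermediate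
14 | 8-chloro-3-[4-(3-{3-(dimethylamino)-2-[4-(methoxymethoxy)phenyl]propanoyl}-2-(ethenyloxy)-6-(methoxymethoxy)phenoxy)phenyl]-7-(methoxymethoxy)-4H-chromen-4-one (racemic Mannich base, not isolated) | COCOc1ccc(C(CN(C)C)C(=O)c2ccc(OCOC)c(Oc3ccc(-c4coc5c(Cl)c(OCOC)ccc5c4=O)cc3)c2OC=C)cc1 | intermediate
15 | 1-{3-[4-(8-chloro-7-(methoxymethoxy)-4-oxo-4H-chromen-3-yl)phenoxy]-2-(ethenyloxy)-4-(methoxymethoxy)phenyl}-2-[4-(methoxymethoxy)phenyl]prop-2-en-1-one | C=COc1c(C(=O)C(=C)c2ccc(OCOC)cc2)ccc(OCOC)c1Oc1ccc(-c2coc3c(Cl)c(OCOC)ccc3c2=O)cc1 | intermediate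
16 | 8-chloro-7-(methoxymethoxy)-3-[4-({7-(methoxymethoxy)-3-[4-(methoxymethoxy)phenyl]-4-oxo-4H-chromen-8-yl}oxy)phenyl]-4H-chromen-4-one | COCOc1ccc2c(=O)c(-c3ccc(OCOC)cc3)coc2c1Oc1ccc(-c2coc3c(Cl)c(OCOC)ccc3c2=O)cc1 | intermediate
17 | bisoflavolin J | O=c1c(-c2ccc(Oc3c(O)ccc4c(=O)c(-c5ccc(O)cc5)coc34)cc2)coc2c(Cl)c(O)ccc12 | target

**Step count and risks**

Total step count: 10. Longest linear sequence: 10 steps (from 1 and 2 to 17).

Steps most likely to fail:

Step 9. The catalyst may be held as the heteroatom-stabilised carbene and not turn over, or intermolecular dimerisation of the enone may outpace closure. The fallback uses known chemistry, sets out from 12 and comes back at 16. Heating 12 with N,N-dimethylformamide dimethyl acetal in toluene at 90 °C should convert the deoxybenzoin methylene into the dimethylaminomethylene ketone (enaminone) F1. Its free ortho-hydroxyl then adds to the enamine carbon and expels dimethylamine, the standard enaminone ring closure to isoflavones, to give 16 without passing through 13 and 15.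

Step 7. The iridium aryloxide of the hindered, hydrogen-bonded hydroxyl may form too slowly, so that the phenol is recovered or O-acetylated instead of vinylated. The fallback sets out from 12 and comes back at 16. O-Allylation with allyl bromide and K2CO3 in DMF at 50 °C should give the allyl ether F2. Isomerisation with RuClH(CO)(PPh3)3 in toluene at 80 °C should give the prop-1-enyl ether F3 as an E/Z mixture. Methylenation under the conditions of step 8 passes through the Mannich base F4 to the propenyl ether enone F5. Metathesis of F5 with (H2IMes)(PCy3)Cl2Ru=CHPh under the conditions of step 9 closes the same ring with loss of propene and gives 16.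

Step 8. The iminium ion may attack the β-carbon of the aryl vinyl ether, or the new enone may take up amine or oligomerise under the reaction conditions. The fallback sets out from 13 and comes back at 15. An aldol reaction with paraformaldehyde (1.1 equiv, catalytic K2CO3, DMSO, rt) should give the α-hydroxymethyl ketone F6. Treatment with MsCl and Et3N in CH2Cl2 at 0 °C forms the mesylate F7, which is not isolated and eliminates under the same basic conditions to give 15.

**Further compounds**

F1 | step 9 | 8-chloro-3-[4-(3-{3-(dimethylamino)-2-[4-(methoxymethoxy)phenyl]prop-2-enoyl}-2-hydroxy-6-(methoxymethoxy)phenoxy)phenyl]-7-(methoxymethoxy)-4H-chromen-4-one (enaminone, alkene geometry not controlled) | COCOc1ccc(C(=CN(C)C)C(=O)c2ccc(OCOC)c(Oc3ccc(-c4coc5c(Cl)c(OCOC)ccc5c4=O)cc3)c2O)cc1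
F2 | step 7 | 8-chloro-7-(methoxymethoxy)-3-[4-(6-(methoxymethoxy)-3-{[4-(methoxymethoxy)phenyl]acetyl}-2-(prop-2-en-1-yloxy)phenoxy)phenyl]-4H-chromen-4-one (allyl ether) | COCOc1ccc(CC(=O)c2ccc(OCOC)c(Oc3ccc(-c4coc5c(Cl)c(OCOC)ccc5c4=O)cc3)c2OCC=C)cc1
F3 | step 7 | 8-chloro-7-(methoxymethoxy)-3-[4-(6-(methoxymethoxy)-3-{[4-(methoxymethoxy)phenyl]acetyl}-2-(prop-1-en-1-yloxy)phenoxy)phenyl]-4H-chromen-4-one (propenyl ether, E/Z mixture) | COCOc1ccc(CC(=O)c2ccc(OCOC)c(Oc3ccc(-c4coc5c(Cl)c(OCOC)ccc5c4=O)cc3)c2OC=CC)cc1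
F4 | step 7 | 8-chloro-3-[4-(3-{3-(dimethylamino)-2-[4-(methoxymethoxy)phenyl]propanoyl}-6-(methoxymethoxy)-2-(prop-1-en-1-yloxy)phenoxy)phenyl]-7-(methoxymethoxy)-4H-chromen-4-one (racemic Mannich base, E/Z mixture, not isolated) | COCOc1ccc(C(CN(C)C)C(=O)c2ccc(OCOC)c(Oc3ccc(-c4coc5c(Cl)c(OCOC)ccc5c4=O)cc3)c2OC=CC)cc1
F5 | step 7 | 1-{3-[4-(8-chloro-7-(methoxymethoxy)-4-oxo-4H-chromen-3-yl)phenoxy]-4-(methoxymethoxy)-2-(prop-1-en-1-yloxy)phenyl}-2-[4-(methoxymethoxy)phenyl]prop-2-en-1-one (propenyl ether enone, E/Z mixture) | CC=COc1c(C(=O)C(=C)c2ccc(OCOC)cc2)ccc(OCOC)c1Oc1ccc(-c2coc3c(Cl)c(OCOC)ccc3c2=O)cc1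
F6 | step 8 | 8-chloro-3-[4-(2-(ethenyloxy)-3-{3-hydroxy-2-[4-(methoxymethoxy)phenyl]propanoyl}-6-(methoxymethoxy)phenoxy)phenyl]-7-(methoxymethoxy)-4H-chromen-4-one (racemic α-hydroxymethyl ketone) | COCOc1ccc(C(CO)C(=O)c2ccc(OCOC)c(Oc3ccc(-c4coc5c(Cl)c(OCOC)ccc5c4=O)cc3)c2OC=C)cc1
F7 | step 8 | 3-{3-[4-(8-chloro-7-(methoxymethoxy)-4-oxo-4H-chromen-3-yl)phenoxy]-2-(ethenyloxy)-4-(methoxymethoxy)phenyl}-2-[4-(methoxymethoxy)phenyl]-3-oxopropyl methanesulfonate (racemic mesylate, not isolated) | COCOc1ccc(C(COS(C)(=O)=O)C(=O)c2ccc(OCOC)c(Oc3ccc(-c4coc5c(Cl)c(OCOC)ccc5c4=O)cc3)c2OC=C)cc1
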